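**Plan**

1. Labdane numbering is used: ring A = C1–C5 and C10 (gem-dimethyl at C4), ring B = C5–C10; C8 carries OH and CH3, C9 the chain C11–C15, C10 the angular CH3 (cis to H5).
2. Retrosynthesis: the acetate is removed; C11–C12 is cut (Wittig, then hydrogenation) into a bicyclic C11 aldehyde and a C12–C15 phosphonium salt; C5–C10 and C8–C9 are then cut together (intramolecular Diels–Alder), which opens both rings to an acyclic trienoyl imide. The triene is cut at C5=C6 (Julia–Kocienski), C9–C11 (alkyne carboxylation), C10–CH3 (cuprate) and C3–C4 (nitrile alkylation).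
3. Enabling feature: in ring B the oxygenated C8 is next to C9, which carries the carbonyl-derived C11, and the quaternary C10 is β to C11. Ring B is therefore the adduct of a 1-silyloxy diene C5=C6–C7=C8 and an enoyl dienophile C9=C10, and the C1–C4 chain that links C10 to C5 becomes ring A.
4. Forward: the triene is built linearly, rings A and B close in one step (ring A as the tether ring, ring B as the new cyclohexene), the side chain is joined at C11–C12, both alkenes are hydrogenated, the silyl ethers are removed and the primary alcohol is acetylated.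
5. Stereochemistry: C5, C8, C9 and C10 are set relative to one another by the 2Z, 8E and 10Z olefin geometries and the acyl-endo transition state, and in the absolute sense by a (4S)-4-benzyloxazolidinone auxiliary; C13 comes from (R)-2-methylbutane-1,4-diol.

Key step: step 12

Remark: the target is taken as drawn, a cis-fused decalin (5S,8R,9R,10R,13S in labdane numbering) with H5, H9, the C10 methyl and the C8 hydroxyl on one face; 5-iodopent-1-yne, 2-(2-bromoethyl)-2-methyl-1,3-dioxolane and (4S)-4-benzyl-1,3-oxazolidin-2-one are taken as commercial.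

**Route**

Step 1
Reactants: 1 2-(2-bromoethyl)-2-methyl-1,3-dioxolane; 2 1-phenyl-1H-tetrazole-5-thiol
Product: 3 5-{[2-(2-methyl-1,3-dioxolan-2-yl)ethyl]sulfanyl}-1-phenyl-1H-tetrazole
Conditions: K2CO3, DMF, rt → 50 °C
Reagents that add atoms: none
Why: SN2 S-alkylation of the acidic tetrazolethiol by an unhindered primary bromide under carbonate base (thioether synthesis) is the standard entry to Julia–Kocienski reagents and leaves the ketal untouched.

Step 2
Reactants: 3 5-{[2-(2-methyl-1,3-dioxolan-2-yl)ethyl]sulfanyl}-1-phenyl-1H-tetrazole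
Product: 4 5-{[2-(2-methyl-1,3-dioxolan-2-yl)ethyl]sulfonyl}-1-phenyl-1H-tetrazole
Conditions: 30% H2O2, (NH4)6Mo7O24·4H2O (cat.), EtOH, 0 °C → rt
Reagents that add atoms: hydrogen peroxide, OO
Why: Molybdate-catalysed H2O2 oxidation of a sulfide to the sulfone runs near neutrality, which the dioxolane tolerates.

Step 3
Reactants: 5 2-methylpropanenitrile (isobutyronitrile); 6 5-iodopent-1-yne
Product: 8 2,2-dimethylhept-6-ynenitrile, via lithiated isobutyronitrile 7 (not isolated)
Conditions: LiN(i-Pr)2 and 5 (2.2 equiv each), THF, −78 °C; then 6, −78 °C → rt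
Reagents that add atoms: none
Why: α-Alkylation of a nitrile anion: the small, strongly nucleophilic lithiated isobutyronitrile displaces the primary iodide (SN2) to create the quaternary C4, and the excess anion absorbs the acidic alkyne proton, which returns on work-up.

Step 4
Reactants: 8 2,2-dimethylhept-6-ynenitrile
Product: 10 2,2-dimethylhept-6-ynal, via N-alumino aldimine 9 (not isolated)
Conditions: i-Bu2AlH, CH2Cl2, −78 °C; then 1 M HCl, 0 °C
Reagents that add atoms: water, O
Why: Partial reduction of a nitrile with i-Bu2AlH stops at the N-alumino imine, which hydrolyses to the non-enolisable aldehyde on acidic work-up.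

Step 5
Reactants: 4 5-{[2-(2-methyl-1,3-dioxolan-2-yl)ethyl]sulfonyl}-1-phenyl-1H-tetrazole; 10 2,2-dimethylhept-6-ynal
Product: 12 2-[(2E)-4,4-dimethylnon-2-en-8-yn-1-yl]-2-methyl-1,3-dioxolane, via potassiated sulfone 11 (not isolated)
Conditions: KN(SiMe3)2, DME, −60 °C; then 10, −60 °C → rt
Reagents that add atoms: none
Why: Julia–Kocienski olefination of a 1-phenyltetrazolyl sulfone with an α-branched aldehyde under potassium base in DME is reliably E-selective (anti addition, Smiles rearrangement, anti elimination), which sets the 8E (C5=C6) geometry.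

Step 6
Reactants: 12 2-[(2E)-4,4-dimethylnon-2-en-8-yn-1-yl]-2-methyl-1,3-dioxolane
Product: 14 methyl (8E)-7,7-dimethyl-10-(2-methyl-1,3-dioxolan-2-yl)dec-8-en-2-ynoate, via lithium acetylide 13 (not isolated)
Conditions: n-BuLi, THF, −78 °C; then ClCO2Me, −78 → 0 °C
Reagents that add atoms: methyl chloroformate, COC(Cl)=O
Why: Deprotonation of the terminal alkyne and C-acylation of the acetylide with a chloroformate is the standard route to 2-ynoates; the ketal and the alkene are inert.

Step 7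
Reactants: 14 methyl (8E)-7,7-dimethyl-10-(2-methyl-1,3-dioxolan-2-yl)dec-8-en-2-ynoate
Product: 16 methyl (2Z,8E)-3,7,7-trimethyl-10-(2-methyl-1,3-dioxolan-2-yl)deca-2,8-dienoate, via vinylcuprate adduct 15 (not isolated)
Conditions: Me2CuLi (from CuI and MeLi), THF, −78 °C; MeOH quench at −78 °C
Reagents that add atoms: lithium dimethylcuprate, [Li+].C[Cu-]C
Why: Conjugate syn-carbocupration of a 2-ynoate at −78 °C followed by cold protonation with retention puts the new methyl group cis to H9, so the C1 chain is cis to the ester (2Z); quenching cold prevents equilibration through the allenolate.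

Step 8
Reactants: 16 methyl (2Z,8E)-3,7,7-trimethyl-10-(2-methyl-1,3-dioxolan-2-yl)deca-2,8-dienoate
Product: 17 (2Z,8E)-3,7,7-trimethyl-10-(2-methyl-1,3-dioxolan-2-yl)deca-2,8-dienoic acid
Conditions: LiOH·H2O, THF/MeOH/H2O, 40 °C; then 1 M HCl to pH 5, 0 °C
Reagents that add atoms: lithium hydroxide, [Li+].[OH-]
Why: Saponification of the methyl ester; the base-stable ketal survives because the acidification is stopped at pH 5 in the cold.

Step 9
Reactants: 17 (2Z,8E)-3,7,7-trimethyl-10-(2-methyl-1,3-dioxolan-2-yl)deca-2,8-dienoic acid; 18 (4S)-4-benzyl-1,3-oxazolidin-2-one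
Product: 21 (4S)-4-benzyl-3-[(2Z,8E)-3,7,7-trimethyl-10-(2-methyl-1,3-dioxolan-2-yl)deca-2,8-dienoyl]-1,3-oxazolidin-2-one, via mixed pivalic anhydride 19 (not isolated), via lithiated oxazolidinone 20 (not isolated)
Conditions: 17, PivCl, Et3N, THF, −20 °C; 18, n-BuLi, THF, −78 °C; combined at −78 → 0 °C
Reagents that add atoms: none
Why: N-acylation of the lithiated oxazolidinone by the mixed pivalic anhydride occurs at the less hindered enoyl carbonyl at low temperature, which avoids the ketene pathway that could scramble the 2Z geometry.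

Step 10
Reactants: 21 (4S)-4-benzyl-3-[(2Z,8E)-3,7,7-trimethyl-10-(2-methyl-1,3-dioxolan-2-yl)deca-2,8-dienoyl]-1,3-oxazolidin-2-one
Product: 22 (4S)-4-benzyl-3-[(2Z,8E)-3,7,7-trimethyl-11-oxododeca-2,8-dienoyl]-1,3-oxazolidin-2-one
Conditions: PPTS, acetone/H2O (10:1), 45 °C
Reagents that add atoms: water, O
Why: Acid-catalysed ketal hydrolysis under mild pyridinium catalysis releases the methyl ketone without moving the 8E double bond into conjugation.

Step 11
Reactants: 22 (4S)-4-benzyl-3-[(2Z,8E)-3,7,7-trimethyl-11-oxododeca-2,8-dienoyl]-1,3-oxazolidin-2-one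
Product: 23 (4S)-4-benzyl-3-[(2Z,8E,10Z)-11-{[tert-butyl(dimethyl)silyl]oxy}-3,7,7-trimethyldodeca-2,8,10-trienoyl]-1,3-oxazolidin-2-one
Conditions: TBSOTf, Et3N, CH2Cl2, −78 → 0 °C
Reagents that add atoms: tert-butyldimethylsilyl trifluoromethanesulfonate, CC(C)(C)[Si](C)(C)OS(=O)(=O)C(F)(F)F
Why: Soft enolisation (silyl triflate with a tertiary amine) removes the doubly activated C7 proton (allylic and α to the carbonyl) to give the conjugated silyl dienol ether, and allylic 1,3-strain favours the 10Z isomer in which the silyloxy group rather than the methyl group is syn to C6.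

Step 12
Reactants: 23 (4S)-4-benzyl-3-[(2Z,8E,10Z)-11-{[tert-butyl(dimethyl)silyl]oxy}-3,7,7-trimethyldodeca-2,8,10-trienoyl]-1,3-oxazolidin-2-one
Product: 24 (4S)-4-benzyl-3-{[(1R,2R,4aS,8aR)-2-{[tert-butyl(dimethyl)silyl]oxy}-2,5,5,8a-tetramethyl-1,2,4a,5,6,7,8,8a-octahydronaphthalen-1-yl]carbonyl}-1,3-oxazolidin-2-one
Conditions: Me2AlCl (1.5 equiv), CH2Cl2 (0.02 M), −78 → −20 °C; cold 1 M HCl work-up
Reagents that add atoms: none
Why: Proposed new method: an excess of Me2AlCl turns the imide into the cationic two-point chelate [23·AlMe2]+ (counter-ion Me2AlCl2−), whose s-cis enoyl group is attacked at C10 by the nucleophilic C5 terminus of the silyl dienol ether while C9 closes onto C8, a polarised and asynchronous [4+2] that in its stepwise limit is a vinylogous Mukaiyama–Michael addition followed by collapse of the aluminium enolate onto the silyloxocarbenium ion. The closest known reaction types are the Me2AlCl-promoted intramolecular Diels–Alder reaction of 2,8,10-trienoyl oxazolidinones and the aluminium-Lewis-acid Diels–Alder reaction of hindered silyloxy dienes with β,β-disubstituted enones, but a β,β-disubstituted (Z)-enoyl imide has not been combined with a (Z)-1-silyloxy diene terminus. Ring A closes as the six-membered tether ring through the C5–C10 bond (6-exo-trig in the stepwise limit) and ring B as the cyclohexene of the cycloaddition, completed by the C8–C9 bond. The 2Z geometry fixes C9 against C10 (H9 cis to the C10 methyl), the 8E,10Z geometry fixes C8 against C5 (silyloxy group cis to H5), and the acyl-endo transition state, which for a Z dienophile also holds the tether endo, gives the cis ring fusion and places C11 trans to the C8 oxygen. The absolute sense comes from the 4S benzyl group, which covers the Re face of C9 in the chelate so that the diene adds to the Si face. The step needs endo selectivity, facial selectivity and a diene that can reach an s-cis-like arrangement despite its inside silyloxy group; the chelate, the Z dienophile, the matched polarity (donor C5, acceptor C10) and the C4 gem-dimethyl group, which favours the coiled tether, are the elements that should secure them.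

Step 13
Reactants: 24 (4S)-4-benzyl-3-{[(1R,2R,4aS,8aR)-2-{[tert-butyl(dimethyl)silyl]oxy}-2,5,5,8a-tetramethyl-1,2,4a,5,6,7,8,8a-octahydronaphthalen-1-yl]carbonyl}-1,3-oxazolidin-2-one
Product: 25 [(1S,2R,4aS,8aR)-2-{[tert-butyl(dimethyl)silyl]oxy}-2,5,5,8a-tetramethyl-1,2,4a,5,6,7,8,8a-octahydronaphthalen-1-yl]methanol
Conditions: LiBH4, MeOH (1 equiv), THF, 0 °C → rt
Reagents that add atoms: none
Why: Reductive cleavage of the N-acyl oxazolidinone with LiBH4 delivers hydride to the activated exocyclic carbonyl and releases the auxiliary for recovery; the silyl ether, the alkene and the four stereocentres are not affected.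

Step 14
Reactants: 25 [(1S,2R,4aS,8aR)-2-{[tert-butyl(dimethyl)silyl]oxy}-2,5,5,8a-tetramethyl-1,2,4a,5,6,7,8,8a-octahydronaphthalen-1-yl]methanol
Product: 26 (1R,2R,4aS,8aR)-2-{[tert-butyl(dimethyl)silyl]oxy}-2,5,5,8a-tetramethyl-1,2,4a,5,6,7,8,8a-octahydronaphthalene-1-carbaldehyde
Conditions: Dess–Martin periodinane, CH2Cl2, 0 °C → rt
Reagents that add atoms: none
Why: Dess–Martin oxidation converts the hindered primary alcohol into the aldehyde under neutral, non-enolising conditions, so C9 is not epimerised and the C8 silyloxy group is not eliminated.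

Step 15
Reactants: 27 (2R)-2-methylbutane-1,4-diol
Product: 28 (2R)-2-methyl-4-{[tri(propan-2-yl)silyl]oxy}butan-1-ol
Conditions: TIPSCl (1.0 equiv), imidazole, CH2Cl2, −20 → 0 °C
Reagents that add atoms: chlorotri(propan-2-yl)silane, CC(C)[Si](Cl)(C(C)C)C(C)C
Why: Silylation with the bulky TIPSCl should favour the unbranched C15 hydroxyl over the β-branched C12 hydroxyl (steric differentiation of two primary alcohols); the minor regioisomer and the bis-ether are removed by chromatography.

Step 16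
Reactants: 28 (2R)-2-methyl-4-{[tri(propan-2-yl)silyl]oxy}butan-1-ol
Product: 29 {[(3R)-4-iodo-3-methylbutyl]oxy}tri(propan-2-yl)silane
Conditions: PPh3, I2, imidazole, CH2Cl2, 0 °C → rt
Reagents that add atoms: iodine, II
Why: Appel-type iodination replaces the remaining primary hydroxyl by iodide through SN2 at a carbon that is not stereogenic, so C13 is untouched.

Step 17
Reactants: 29 {[(3R)-4-iodo-3-methylbutyl]oxy}tri(propan-2-yl)silane
Product: 30 [(2R)-2-methyl-4-{[tri(propan-2-yl)silyl]oxy}butyl]triphenylphosphonium iodide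
Conditions: PPh3, MeCN, 80 °C
Reagents that add atoms: triphenylphosphine, c1ccc(cc1)P(c1ccccc1)c1ccccc1
Why: SN2 quaternisation of PPh3 by the primary iodide on heating gives the Wittig salt; the TIPS ether is stable.

Step 18
Reactants: 30 [(2R)-2-methyl-4-{[tri(propan-2-yl)silyl]oxy}butyl]triphenylphosphonium iodide; 26 (1R,2R,4aS,8aR)-2-{[tert-butyl(dimethyl)silyl]oxy}-2,5,5,8a-tetramethyl-1,2,4a,5,6,7,8,8a-octahydronaphthalene-1-carbaldehyde
Product: 32 tert-butyl(dimethyl){[(1R,2R,4aS,8aR)-2,5,5,8a-tetramethyl-1-[(1Z,3R)-3-methyl-5-{[tri(propan-2-yl)silyl]oxy}pent-1-en-1-yl]-1,2,4a,5,6,7,8,8a-octahydronaphthalen-2-yl]oxy}silane, via phosphorus ylide 31 (not isolated)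
Conditions: 30, NaN(SiMe3)2, THF, −78 → 0 °C; then 26, −78 °C → rt
Reagents that add atoms: none
Why: Wittig olefination with a non-stabilised ylide, a compact and highly nucleophilic reagent suited to hindered aldehydes, forms the C11=C12 bond at low temperature; the alkene geometry (expected mainly Z) is irrelevant because the bond is hydrogenated next.

Step 19
Reactants: 32 tert-butyl(dimethyl){[(1R,2R,4aS,8aR)-2,5,5,8a-tetramethyl-1-[(1Z,3R)-3-methyl-5-{[tri(propan-2-yl)silyl]oxy}pent-1-en-1-yl]-1,2,4a,5,6,7,8,8a-octahydronaphthalen-2-yl]oxy}silane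
Product: 33 tert-butyl(dimethyl){[(1R,2R,4aS,8aR)-2,5,5,8a-tetramethyl-1-[(3S)-3-methyl-5-{[tri(propan-2-yl)silyl]oxy}pentyl]decahydronaphthalen-2-yl]oxy}silane
Conditions: H2 (1 atm), PtO2, EtOAc, rt
Reagents that add atoms: none
Why: Heterogeneous hydrogenation over PtO2 saturates both disubstituted alkenes without creating a stereocentre, and platinum is chosen to avoid hydrogenolysis of the allylic C8–O bond before C6=C7 is reduced.

Step 20
Reactants: 33 tert-butyl(dimethyl){[(1R,2R,4aS,8aR)-2,5,5,8a-tetramethyl-1-[(3S)-3-methyl-5-{[tri(propan-2-yl)silyl]oxy}pentyl]decahydronaphthalen-2-yl]oxy}silane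
Product: 34 (1R,2R,4aS,8aR)-1-[(3S)-5-hydroxy-3-methylpentyl]-2,5,5,8a-tetramethyldecahydronaphthalen-2-ol
Conditions: Bu4NF, THF, 50 °C
Reagents that add atoms: none
Why: Fluoride-mediated desilylation removes the primary TIPS ether readily and the hindered tertiary TBS ether on warming.

Step 21
Reactants: 34 (1R,2R,4aS,8aR)-1-[(3S)-5-hydroxy-3-methylpentyl]-2,5,5,8a-tetramethyldecahydronaphthalen-2-ol
Product: 35 (3S)-5-[(1R,2R,4aS,8aR)-2-hydroxy-2,5,5,8a-tetramethyldecahydronaphthalen-1-yl]-3-methylpentyl acetate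
Conditions: Ac2O, pyridine, CH2Cl2, 0 °C → rt
Reagents that add atoms: acetic anhydride, CC(=O)OC(C)=O
Why: Acetylation with Ac2O/pyridine in the absence of an acyl-transfer catalyst is selective for the primary hydroxyl; the tertiary, neopentyl-like C8 hydroxyl does not react.

**Compound list**

1 | 2-(2-bromoethyl)-2-methyl-1,3-dioxolane | CC1(CCBr)OCCO1 | starting material
2 | 1-phenyl-1H-tetrazole-5-thiol | SC1=NN=NN1c1ccccc1 | starting material
3 | 5-{[2-(2-methyl-1,3-dioxolan-2-yl)ethyl]sulfanyl}-1-phenyl-1H-tetrazole | CC1(CCSC2=NN=NN2c2ccccc2)OCCO1 | intermediate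
4 | 5-{[2-(2-methyl-1,3-dioxolan-2-yl)ethyl]sulfonyl}-1-phenyl-1H-tetrazole | CC1(CCS(=O)(=O)C2=NN=NN2c2ccccc2)OCCO1 | intermediate
5 | 2-methylpropanenitrile (isobutyronitrile) | CC(C)C#N | starting material
6 | 5-iodopent-1-yne | C#CCCCI | starting material
7 | lithiated isobutyronitrile (formed in the flask) | [Li+].CC(C)=C=[N-] | intermediate
8 | 2,2-dimethylhept-6-ynenitrile | N#CC(C)(C)CCCC#C | intermediate
9 | N-[bis(2-methylpropyl)alumanyl]-2,2-dimethylhept-6-yn-1-imine (formed in the flask) | CC(C)C[Al](CC(C)C)N=CC(C)(C)CCCC#C | intermediate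
10 | 2,2-dimethylhept-6-ynal | O=CC(C)(C)CCCC#C | intermediate
11 | potassium α-sulfonyl carbanion of 4 (formed in the flask) | [K+].CC1(C[CH-]S(=O)(=O)C2=NN=NN2c2ccccc2)OCCO1 | intermediate
12 | 2-[(2E)-4,4-dimethylnon-2-en-8-yn-1-yl]-2-methyl-1,3-dioxolane | CC1(C/C=C/C(C)(C)CCCC#C)OCCO1 | intermediate
13 | lithium acetylide of 12 (formed in the flask) | [Li]C#CCCCC(C)(C)/C=C/CC1(C)OCCO1 | intermediate
14 | methyl (8E)-7,7-dimethyl-10-(2-methyl-1,3-dioxolan-2-yl)dec-8-en-2-ynoate | COC(=O)C#CCCCC(C)(C)/C=C/CC1(C)OCCO1 | intermediate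
15 | lithium methyl(alkenyl)cuprate from syn addition to 14, copper on C2 cis to the new C3 methyl (formed in the flask) | [Li+].COC(=O)/C([Cu-]C)=C(C)\CCCC(C)(C)/C=C/CC1(C)OCCO1 | intermediate
16 | methyl (2Z,8E)-3,7,7-trimethyl-10-(2-methyl-1,3-dioxolan-2-yl)deca-2,8-dienoate | COC(=O)/C=C(C)\CCCC(C)(C)/C=C/CC1(C)OCCO1 | intermediate
17 | (2Z,8E)-3,7,7-trimethyl-10-(2-methyl-1,3-dioxolan-2-yl)deca-2,8-dienoic acid | OC(=O)/C=C(C)\CCCC(C)(C)/C=C/CC1(C)OCCO1 | intermediate
18 | (4S)-4-benzyl-1,3-oxazolidin-2-one | O=C1N[C@@H](Cc2ccccc2)CO1 | starting material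
19 | mixed anhydride of 17 and pivalic acid (formed in the flask) | CC(C)(C)C(=O)OC(=O)/C=C(C)\CCCC(C)(C)/C=C/CC1(C)OCCO1 | intermediate
20 | N-lithio derivative of 18 (formed in the flask) | [Li]N1[C@@H](Cc2ccccc2)COC1=O | intermediate
21 | (4S)-4-benzyl-3-[(2Z,8E)-3,7,7-trimethyl-10-(2-methyl-1,3-dioxolan-2-yl)deca-2,8-dienoyl]-1,3-oxazolidin-2-one | O=C1OC[C@H](Cc2ccccc2)N1C(=O)/C=C(C)\CCCC(C)(C)/C=C/CC3(C)OCCO3 | intermediate
22 | (4S)-4-benzyl-3-[(2Z,8E)-3,7,7-trimethyl-11-oxododeca-2,8-dienoyl]-1,3-oxazolidin-2-one | O=C1OC[C@H](Cc2ccccc2)N1C(=O)/C=C(C)\CCCC(C)(C)/C=C/CC(C)=O | intermediate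
23 | (4S)-4-benzyl-3-[(2Z,8E,10Z)-11-{[tert-butyl(dimethyl)silyl]oxy}-3,7,7-trimethyldodeca-2,8,10-trienoyl]-1,3-oxazolidin-2-one | O=C1OC[C@H](Cc2ccccc2)N1C(=O)/C=C(C)\CCCC(C)(C)/C=C/C=C(C)\O[Si](C)(C)C(C)(C)C | intermediate
24 | (4S)-4-benzyl-3-{[(1R,2R,4aS,8aR)-2-{[tert-butyl(dimethyl)silyl]oxy}-2,5,5,8a-tetramethyl-1,2,4a,5,6,7,8,8a-octahydronaphthalen-1-yl]carbonyl}-1,3-oxazolidin-2-one | O=C1OC[C@H](Cc2ccccc2)N1C(=O)[C@@H]3[C@]4(C)CCCC(C)(C)[C@@H]4C=C[C@@]3(C)O[Si](C)(C)C(C)(C)C | intermediate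
25 | [(1S,2R,4aS,8aR)-2-{[tert-butyl(dimethyl)silyl]oxy}-2,5,5,8a-tetramethyl-1,2,4a,5,6,7,8,8a-octahydronaphthalen-1-yl]methanol | OC[C@@H]1[C@]2(C)CCCC(C)(C)[C@@H]2C=C[C@@]1(C)O[Si](C)(C)C(C)(C)C | intermediate
26 | (1R,2R,4aS,8aR)-2-{[tert-butyl(dimethyl)silyl]oxy}-2,5,5,8a-tetramethyl-1,2,4a,5,6,7,8,8a-octahydronaphthalene-1-carbaldehyde | O=C[C@@H]1[C@]2(C)CCCC(C)(C)[C@@H]2C=C[C@@]1(C)O[Si](C)(C)C(C)(C)C | intermediate
27 | (2R)-2-methylbutane-1,4-diol | OCC[C@@H](C)CO | starting material
28 | (2R)-2-methyl-4-{[tri(propan-2-yl)silyl]oxy}butan-1-ol | CC(C)[Si](OCC[C@@H](C)CO)(C(C)C)C(C)C | intermediate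
29 | {[(3R)-4-iodo-3-methylbutyl]oxy}tri(propan-2-yl)silane | CC(C)[Si](OCC[C@@H](C)CI)(C(C)C)C(C)C | intermediate
30 | [(2R)-2-methyl-4-{[tri(propan-2-yl)silyl]oxy}butyl]triphenylphosphonium iodide | CC(C)[Si](OCC[C@@H](C)C[P+](c1ccccc1)(c1ccccc1)c1ccccc1)(C(C)C)C(C)C.[I-] | intermediate
31 | phosphorus ylide of 30 (formed in the flask) | CC(C)[Si](OCC[C@@H](C)C=P(c1ccccc1)(c1ccccc1)c1ccccc1)(C(C)C)C(C)C | intermediate
32 | tert-butyl(dimethyl){[(1R,2R,4aS,8aR)-2,5,5,8a-tetramethyl-1-[(1Z,3R)-3-methyl-5-{[tri(propan-2-yl)silyl]oxy}pent-1-en-1-yl]-1,2,4a,5,6,7,8,8a-octahydronaphthalen-2-yl]oxy}silane | CC(C)[Si](OCC[C@@H](C)/C=C\[C@@H]1[C@]2(C)CCCC(C)(C)[C@@H]2C=C[C@@]1(C)O[Si](C)(C)C(C)(C)C)(C(C)C)C(C)C | intermediate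
33 | tert-butyl(dimethyl){[(1R,2R,4aS,8aR)-2,5,5,8a-tetramethyl-1-[(3S)-3-methyl-5-{[tri(propan-2-yl)silyl]oxy}pentyl]decahydronaphthalen-2-yl]oxy}silane | CC(C)[Si](OCC[C@@H](C)CC[C@@H]1[C@]2(C)CCCC(C)(C)[C@@H]2CC[C@@]1(C)O[Si](C)(C)C(C)(C)C)(C(C)C)C(C)C | intermediate
34 | (1R,2R,4aS,8aR)-1-[(3S)-5-hydroxy-3-methylpentyl]-2,5,5,8a-tetramethyldecahydronaphthalen-2-ol | OCC[C@@H](C)CC[C@@H]1[C@]2(C)CCCC(C)(C)[C@@H]2CC[C@@]1(C)O | intermediate
35 | (3S)-5-[(1R,2R,4aS,8aR)-2-hydroxy-2,5,5,8a-tetramethyldecahydronaphthalen-1-yl]-3-methylpentyl acetate | CC(=O)OCC[C@@H](C)CC[C@@H]1[C@]2(C)CCCC(C)(C)[C@@H]2CC[C@@]1(C)O | target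

**Step count**

Total: 21 steps. Longest linear sequence: 16 steps (steps 3–14 and 18–21 from isobutyronitrile; the same length through steps 1, 2, 5–14 and 18–21 from the bromo ketal).

**Steps most likely to fail**

Step 12 (intramolecular Diels–Alder). The chelated β,β-disubstituted enoyl group may be attacked too slowly. The Lewis acid could then strip the silyl group from the dienol ether, or the reaction could stop at an open-chain conjugate adduct formed from the s-trans diene. Leakage of endo or facial selectivity would show up as diastereomers. The fallback uses known chemistry, sets out from 16 and returns at 25. It gives up the auxiliary and the Lewis acid in favour of the classical thermal intramolecular Diels–Alder reaction of a 2,8,10-trienoate, followed by resolution. Ketal hydrolysis of 16 (PPTS, aqueous acetone) gives methyl (2Z,8E)-3,7,7-trimethyl-11-oxododeca-2,8-dienoate F1. Silylation as in step 11 gives methyl (2Z,8E,10Z)-11-{[tert-butyl(dimethyl)silyl]oxy}-3,7,7-trimethyldodeca-2,8,10-trienoate F2. Heating F2 in toluene at 170–190 °C (sealed silylated vessel, BHT) should give racemic methyl (1R*,2R*,4aS*,8aR*)-2-{[tert-butyl(dimethyl)silyl]oxy}-2,5,5,8a-tetramethyl-1,2,4a,5,6,7,8,8a-octahydronaphthalene-1-carboxylate F3, to be separated from any trans-fused isomer; a [1,5]-hydrogen shift of the diene is blocked because neither inside position carries a transferable C–H. LiAlH4 reduction gives the racemic alcohol rac-[(1S,2R,4aS,8aR)-2-{[tert-butyl(dimethyl)silyl]oxy}-2,5,5,8a-tetramethyl-1,2,4a,5,6,7,8,8a-octahydronaphthalen-1-yl]methanol F4, which is resolved by preparative chromatography on a chiral stationary phase to give 25.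

Step 18 (Wittig union). Addition of the branched ylide to an aldehyde whose α-carbon lies between two quaternary carbons may be slower than deprotonation at C9, which would cause epimerisation or β-elimination of the C8 silyloxy group. The fallback sets out from 26 and 29 and returns at 33; it replaces olefination by carbonyl addition and radical deoxygenation. Iodine–lithium exchange on 29 (t-BuLi, Et2O, −78 °C) gives [(2S)-2-methyl-4-{[tri(propan-2-yl)silyl]oxy}butyl]lithium F5, a smaller and more nucleophilic carbanion. Its addition to 26 gives (3R)-1-[(1S,2R,4aS,8aR)-2-{[tert-butyl(dimethyl)silyl]oxy}-2,5,5,8a-tetramethyl-1,2,4a,5,6,7,8,8a-octahydronaphthalen-1-yl]-3-methyl-5-{[tri(propan-2-yl)silyl]oxy}pentan-1-ol F6 as both C11 epimers. Hydrogenation (H2, PtO2, EtOAc) removes the ring alkene before the radical step and gives the decahydronaphthalene carbinol F7. PhOC(S)Cl with pyridine and DMAP gives the O-phenyl thionocarbonate F8, and Barton–McCombie deoxygenation (Bu3SnH, AIBN, toluene, 90 °C) gives 33.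

Step 13 (removal of the auxiliary). Hydride may attack the ring carbonyl of the oxazolidinone instead of the exocyclic acyl carbon, which is shielded by two neighbouring quaternary carbons; this would open the auxiliary to a hydroxy amide. The fallback sets out from 24 and returns at 25; it uses the acyl oxygen itself as the nucleophile. Iodolactonisation (I2, NaHCO3, MeCN/H2O) engages the γ,δ-alkene C6=C7 to give the bridged iodolactone (lactone oxygen on C7, iodine on C6, labdane numbering) F9 and frees 18. Zn in AcOH reopens it by reductive elimination to (1R,2R,4aS,8aR)-2-{[tert-butyl(dimethyl)silyl]oxy}-2,5,5,8a-tetramethyl-1,2,4a,5,6,7,8,8a-octahydronaphthalene-1-carboxylic acid F10 with the C6=C7 alkene restored, and LiAlH4 reduces F10 to 25.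

**Further compounds**

F1 | step 12 | methyl (2Z,8E)-3,7,7-trimethyl-11-oxododeca-2,8-dienoate | COC(=O)/C=C(C)\CCCC(C)(C)/C=C/CC(C)=O
F2 | step 12 | methyl (2Z,8E,10Z)-11-{[tert-butyl(dimethyl)silyl]oxy}-3,7,7-trimethyldodeca-2,8,10-trienoate | COC(=O)/C=C(C)\CCCC(C)(C)/C=C/C=C(C)\O[Si](C)(C)C(C)(C)C
F3 | step 12 | racemic methyl (1R*,2R*,4aS*,8aR*)-2-{[tert-butyl(dimethyl)silyl]oxy}-2,5,5,8a-tetramethyl-1,2,4a,5,6,7,8,8a-octahydronaphthalene-1-carboxylate (one enantiomer drawn) | COC(=O)[C@@H]1[C@]2(C)CCCC(C)(C)[C@@H]2C=C[C@@]1(C)O[Si](C)(C)C(C)(C)C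
F4 | step 12 | racemic [(1S*,2R*,4aS*,8aR*)-2-{[tert-butyl(dimethyl)silyl]oxy}-2,5,5,8a-tetramethyl-1,2,4a,5,6,7,8,8a-octahydronaphthalen-1-yl]methanol, the racemate of 25 (one enantiomer drawn) | OC[C@@H]1[C@]2(C)CCCC(C)(C)[C@@H]2C=C[C@@]1(C)O[Si](C)(C)C(C)(C)C
F5 | step 18 | [(2S)-2-methyl-4-{[tri(propan-2-yl)silyl]oxy}butyl]lithium | [Li]C[C@H](C)CCO[Si](C(C)C)(C(C)C)C(C)C
F6 | step 18 | (3R)-1-[(1S,2R,4aS,8aR)-2-{[tert-butyl(dimethyl)silyl]oxy}-2,5,5,8a-tetramethyl-1,2,4a,5,6,7,8,8a-octahydronaphthalen-1-yl]-3-methyl-5-{[tri(propan-2-yl)silyl]oxy}pentan-1-ol (both C1 epimers) | CC(C)[Si](OCC[C@@H](C)CC(O)[C@@H]1[C@]2(C)CCCC(C)(C)[C@@H]2C=C[C@@]1(C)O[Si](C)(C)C(C)(C)C)(C(C)C)C(C)C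
F7 | step 18 | (3R)-1-[(1S,2R,4aS,8aR)-2-{[tert-butyl(dimethyl)silyl]oxy}-2,5,5,8a-tetramethyldecahydronaphthalen-1-yl]-3-methyl-5-{[tri(propan-2-yl)silyl]oxy}pentan-1-ol (both C1 epimers) | CC(C)[Si](OCC[C@@H](C)CC(O)[C@@H]1[C@]2(C)CCCC(C)(C)[C@@H]2CC[C@@]1(C)O[Si](C)(C)C(C)(C)C)(C(C)C)C(C)C
F8 | step 18 | O-phenyl thionocarbonate of F7 | CC(C)[Si](OCC[C@@H](C)CC(OC(=S)Oc1ccccc1)[C@@H]1[C@]2(C)CCCC(C)(C)[C@@H]2CC[C@@]1(C)O[Si](C)(C)C(C)(C)C)(C(C)C)C(C)C
F9 | step 13 | bridged iodolactone from 24: C11 carboxyl closed onto C7, iodine on C6, C8 silyl ether retained | O=C1O[C@H]2[C@H](I)[C@H]3C(C)(C)CCC[C@@]3(C)[C@@H]1[C@]2(C)O[Si](C)(C)C(C)(C)C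
F10 | step 13 | (1R,2R,4aS,8aR)-2-{[tert-butyl(dimethyl)silyl]oxy}-2,5,5,8a-tetramethyl-1,2,4a,5,6,7,8,8a-octahydronaphthalene-1-carboxylic acid | OC(=O)[C@@H]1[C@]2(C)CCCC(C)(C)[C@@H]2C=C[C@@]1(C)O[Si](C)(C)C(C)(C)C
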